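(The numbers in the tables are simulated for substances that don't exist; the scatter is artificial.)

I counted turns.

the same everywhere: Q 7 mol%

|  | G | remark |
|---|---|---|
| autumn | 2.1 M | run made earlier |
| flask | 1.5 M |  |

autumn run (percent of the G charged)

| time / min | Z / % | G / % |
|---|---|---|
| 2.00 | 11 | 89 |
| 4.00 | 18 | 70 |
| 6.00 | 28 | 72 |
| 8.00 | 35 | 61 |

(each reading ± 2 percentage points)

- no earlier run changes the charge of Q; that part of a forecast is a guess

1. factor on the rate of making Z when 50% of the G are converted if Q is charged twice over
2. factor on the rate when 50% of the G are converted if Q is charged at 40 mol% instead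

1. Q was the reagent charged in the smaller amount, so I wrote its balance in turns. A turn is one G converted per charged Q (the turnover number). The turns needed are the conversion over the loading: 7.14 for the flask at 50%.

2. First instants: by 2.00 min the autumn run read Z at 11%, a pace in turns that read 0.786 min⁻¹.

3. Middle: I set aside the autumn G reading of 70% at 4.00 min, because with Z it summed to 88.0%.

4. End: the last Z reading of the autumn run stood at 5.00 turns, and its last pace read 0.500 min⁻¹, slower than the first. But G in the autumn run had fallen to 61%, and the scatter was 2 percentage points, so I could not tell whether Q was being lost. The flask needed more turns than the autumn run showed.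

5. A doubled charge needed 3.57 turns, and 40 mol% needed 1.25. With no run varying Q, I guessed the rate in proportion to Q: factors 2 and 5.71.

6. The forecast differed, lower on both: 1.9 (1.35 to 2.4) and 4.8 (2.2 to 7.5). Its words: “I therefore shade both values down and keep the ranges wide.”

    X ⇌ Q + Z (K = 0.600 M, k = 2.51 s⁻¹)
    G + Q → E (k = 0.0227 M⁻¹ s⁻¹)
    Q → D (k = 0.00117 s⁻¹)
    E ⇌ X (K = 68.0, k = 0.0269 s⁻¹)

The flask gave 2.56 and 8.76, above the forecast's high ends. At the start of the flask, Q went into E 29 times as fast as into D, yet at 10.0 min, before the 15.1 min at which it reached 50%, D held 24.9% of the catalyst. Counted in turns, the flask took its 7.14 at an average 0.473 min⁻¹. Per charged Q, the doubled charge, needing 3.57 turns, ran 1.28 times the flask's pace at 50%, and 40 mol%, needing 1.25, ran 1.53 times it.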